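**Retrosynthetic overview**
- Thiocladospolide F (20) is a C2-symmetric sulfide, cut at both C–S bonds into two molecules of the 12-membered enone lactone 17 and one sulfide equivalent (double sulfa-Michael addition, then desilylation).
- Each 12-membered ring is closed before the sulfur bridge is made, by Yamaguchi macrolactonization of seco acid 15; this is the only ring-forming step.
- The (E)-4-oxobut-2-enoic acid end of 15 is unmasked from the 2-substituted furan 12 by oxidative ring opening.
- 12 is cut at C8–C9 into fragment A (iodide 5, from furfural, stereocentre by Brown allylation) and fragment B (chloro alcohol 10, from methyl acetoacetate, stereocentre by Noyori hydrogenation), joined by a copper-catalysed sp3–sp3 coupling.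

Assumption: the SMILES is read as the symmetric sulfide with both rings 3S,6S,12R (oxacyclododecane numbering); (−)-B-allyldiisopinocampheylborane is bought as its commercial 1 M solution.

**Fragment A**

Step 1
Reactants: 1 furfural
Product: 2 (S)-1-(furan-2-yl)but-3-en-1-ol
Conditions: (−)-Ipc2B(allyl) (1 M in pentane, 1.2 equiv), Et2O, −78 °C; then NaOH, H2O2, 0 °C → rt
Reagents that add atoms: (−)-B-allyldiisopinocampheylborane, C=CCB([C@@H]1C[C@@H]2C[C@H]([C@H]1C)C2(C)C)[C@@H]1C[C@@H]2C[C@H]([C@H]1C)C2(C)C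
Why: Brown asymmetric allylboration through a chair transition state delivers allyl to the si face of the aldehyde with the reagent derived from (+)-α-pinene, setting the furyl carbinol as S (later C6 of each ring).

Step 2
Reactants: 2 (S)-1-(furan-2-yl)but-3-en-1-ol
Product: 3 (S)-tert-butyl{[1-(furan-2-yl)but-3-en-1-yl]oxy}dimethylsilane
Conditions: TBSCl, imidazole, DMF, rt
Reagents that add atoms: tert-butyldimethylsilyl chloride, CC(C)(C)[Si](C)(C)Cl
Why: Standard silyl ether formation; the blocked furyl carbinol cannot undergo Achmatowicz rearrangement when the furan is oxidised in step 10.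

Step 3
Reactants: 3 (S)-tert-butyl{[1-(furan-2-yl)but-3-en-1-yl]oxy}dimethylsilane
Product: 4 (S)-4-[(tert-butyldimethylsilyl)oxy]-4-(furan-2-yl)butan-1-ol
Conditions: 9-BBN, THF, 0 °C → rt; then NaOH, H2O2, 0 °C
Reagents that add atoms: hydrogen peroxide, OO
Why: Anti-Markovnikov hydroboration–oxidation; the bulky borane takes the terminal alkene and leaves the furan untouched.

Step 4
Reactants: 4 (S)-4-[(tert-butyldimethylsilyl)oxy]-4-(furan-2-yl)butan-1-ol
Product: 5 (S)-tert-butyl[1-(furan-2-yl)-4-iodobutoxy]dimethylsilane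
Conditions: I2, PPh3, imidazole, CH2Cl2, 0 °C
Reagents that add atoms: iodine, II
Why: Appel-type (Garegg–Samuelsson) iodination of the primary alcohol under near-neutral conditions that the furan and silyl ether tolerate.

**Fragment B**

Step 5
Reactants: 6 methyl acetoacetate
Product: 7 methyl (R)-3-hydroxybutanoate
Conditions: H2 (50 atm), RuCl2[(R)-BINAP] (dichloro[(R)-2,2'-bis(diphenylphosphino)-1,1'-binaphthyl]ruthenium, 0.1 mol %), MeOH, 50 °C
Reagents that add atoms: none
Why: Noyori asymmetric hydrogenation of the chelated β-keto ester, in which the (R)-BINAP ligand directs hydride to one face and gives the R carbinol (later C12 of each ring).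

Step 6
Reactants: 7 methyl (R)-3-hydroxybutanoate
Product: 8 (R)-butane-1,3-diol
Conditions: LiAlH4, THF, 0 °C → rt; aqueous work-up
Reagents that add atoms: none
Why: Hydride reduction of the ester to the primary alcohol without touching the stereocentre.

Step 7
Reactants: 8 (R)-butane-1,3-diol
Product: 9 (R)-3-hydroxybutyl 4-methylbenzenesulfonate
Conditions: TsCl (1.05 equiv), pyridine, CH2Cl2, −20 → 0 °C
Reagents that add atoms: 4-methylbenzenesulfonyl chloride, Cc1ccc(cc1)S(Cl)(=O)=O
Why: Selective sulfonylation of the less hindered primary hydroxyl.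

Step 8
Reactants: 9 (R)-3-hydroxybutyl 4-methylbenzenesulfonate
Product: 10 (R)-4-chlorobutan-2-ol
Conditions: LiCl, DMF, 50 °C
Reagents that add atoms: lithium chloride, [Li+].[Cl-]
Why: SN2 displacement of the primary tosylate by chloride under neutral conditions, which avoids oxetane formation.

**Union and end game**

Step 9
Reactants: 5 (S)-tert-butyl[1-(furan-2-yl)-4-iodobutoxy]dimethylsilane; 10 (R)-4-chlorobutan-2-ol (3 equiv)
Product: 12 (2R,8S)-8-[(tert-butyldimethylsilyl)oxy]-8-(furan-2-yl)octan-2-ol, via alkoxide Grignard reagent 11 (not isolated)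
Conditions: 10, i-PrMgCl, THF, −20 °C; Mg, BrCH2CH2Br (cat.), reflux; then 5, Li2CuCl4 (5 mol %), THF, −30 → 0 °C; aq NH4Cl
Reagents that add atoms: none
Why: Normant-type alkoxide Grignard formation followed by Kochi (Fouquet–Schlosser) copper-catalysed sp3–sp3 coupling with the primary iodide gives the full C5–C12 chain with the secondary hydroxyl already free and both stereocentres untouched.

Step 10
Reactants: 12 (2R,8S)-8-[(tert-butyldimethylsilyl)oxy]-8-(furan-2-yl)octan-2-ol
Product: 15 (2E,5S,11R)-5-[(tert-butyldimethylsilyl)oxy]-11-hydroxy-4-oxododec-2-enoic acid, via Z-enal 13 (not isolated), via E-enal 14 (not isolated)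
Conditions: NBS (1.05 equiv), NaHCO3, acetone–H2O (10:1), −15 °C; pyridine (cat.), rt; then NaClO2, NaH2PO4, 2-methylbut-2-ene, t-BuOH–H2O, 0 °C → rt
Reagents that add atoms: water, O; sodium chlorite, [Na+].[O-]Cl=O
Why: Oxidative furan ring opening by NBS in water gives the cis-4-oxo-enal, pyridine isomerises it to the E isomer and Pinnick oxidation takes the aldehyde to the acid, all without touching the α-silyloxy stereocentre.

Step 11
Reactants: 15 (2E,5S,11R)-5-[(tert-butyldimethylsilyl)oxy]-11-hydroxy-4-oxododec-2-enoic acid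
Product: 17 (3E,6S,12R)-6-[(tert-butyldimethylsilyl)oxy]-12-methyl-1-oxacyclododec-3-ene-2,5-dione, via mixed anhydride 16 (not isolated)
Conditions: 2,4,6-Cl3C6H2COCl, Et3N, THF, rt; then slow addition to DMAP, toluene (1 mM), 40 °C
Reagents that add atoms: none
Why: Yamaguchi macrolactonization under high dilution closes the 12-membered ring by acyl transfer to the only free hydroxyl, so C12 keeps its R configuration.

Step 12
Reactants: 17 (3E,6S,12R)-6-[(tert-butyldimethylsilyl)oxy]-12-methyl-1-oxacyclododec-3-ene-2,5-dione (2 equiv)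
Product: 20 thiocladospolide F [(3S,3'S,6S,6'S,12R,12'R)-3,3'-sulfanediylbis(6-hydroxy-12-methyl-1-oxacyclododecane-2,5-dione)], via monothiol 18 (not isolated), via bis-silyl sulfide 19 (not isolated)
Conditions: NaSH·xH2O (1 equiv), Et3N (0.2 equiv), degassed MeCN–H2O (20:1), −20 → 0 °C, Ar; then 48% aq HF, MeCN, 0 °C → rt
Reagents that add atoms: sodium hydrosulfide, [Na+].[SH-]
Why: Double sulfa-Michael addition, in which hydrosulfide and then the resulting thiolate add β to the ketone (C3 of each ring) from the open peripheral face of the macrocyclic E-enone; the reversible addition is expected to settle on the 3S configuration of the natural 3-thio adducts under substrate control, and acidic HF then removes both silyl ethers without retro-Michael cleavage.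

**Compound list**

1 | furfural | O=Cc1ccco1 | starting material
2 | (S)-1-(furan-2-yl)but-3-en-1-ol | C=CC[C@H](O)c1ccco1 | intermediate
3 | (S)-tert-butyl{[1-(furan-2-yl)but-3-en-1-yl]oxy}dimethylsilane | C=CC[C@H](O[Si](C)(C)C(C)(C)C)c1ccco1 | intermediate
4 | (S)-4-[(tert-butyldimethylsilyl)oxy]-4-(furan-2-yl)butan-1-ol | OCCC[C@H](O[Si](C)(C)C(C)(C)C)c1ccco1 | intermediate
5 | (S)-tert-butyl[1-(furan-2-yl)-4-iodobutoxy]dimethylsilane | ICCC[C@H](O[Si](C)(C)C(C)(C)C)c1ccco1 | intermediate
6 | methyl acetoacetate | COC(=O)CC(C)=O | starting material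
7 | methyl (R)-3-hydroxybutanoate | C[C@@H](O)CC(=O)OC | intermediate
8 | (R)-butane-1,3-diol | C[C@@H](O)CCO | intermediate
9 | (R)-3-hydroxybutyl 4-methylbenzenesulfonate | C[C@@H](O)CCOS(=O)(=O)c1ccc(C)cc1 | intermediate
10 | (R)-4-chlorobutan-2-ol | C[C@@H](O)CCCl | intermediate
11 | chloromagnesium (R)-4-(chloromagnesio)butan-2-olate (alkoxide Grignard reagent) | C[C@@H](O[Mg]Cl)CC[Mg]Cl | intermediate
12 | (2R,8S)-8-[(tert-butyldimethylsilyl)oxy]-8-(furan-2-yl)octan-2-ol | C[C@@H](O)CCCCC[C@H](O[Si](C)(C)C(C)(C)C)c1ccco1 | intermediate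
13 | (2Z,5S,11R)-5-[(tert-butyldimethylsilyl)oxy]-11-hydroxy-4-oxododec-2-enal | C[C@@H](O)CCCCC[C@H](O[Si](C)(C)C(C)(C)C)C(=O)/C=C\C=O | intermediate
14 | (2E,5S,11R)-5-[(tert-butyldimethylsilyl)oxy]-11-hydroxy-4-oxododec-2-enal | C[C@@H](O)CCCCC[C@H](O[Si](C)(C)C(C)(C)C)C(=O)/C=C/C=O | intermediate
15 | (2E,5S,11R)-5-[(tert-butyldimethylsilyl)oxy]-11-hydroxy-4-oxododec-2-enoic acid | C[C@@H](O)CCCCC[C@H](O[Si](C)(C)C(C)(C)C)C(=O)/C=C/C(=O)O | intermediate
16 | mixed anhydride of 15 with 2,4,6-trichlorobenzoic acid | C[C@@H](O)CCCCC[C@H](O[Si](C)(C)C(C)(C)C)C(=O)/C=C/C(=O)OC(=O)c1c(Cl)cc(Cl)cc1Cl | intermediate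
17 | (3E,6S,12R)-6-[(tert-butyldimethylsilyl)oxy]-12-methyl-1-oxacyclododec-3-ene-2,5-dione | C[C@@H]1CCCCC[C@H](O[Si](C)(C)C(C)(C)C)C(=O)/C=C/C(=O)O1 | intermediate
18 | (3S,6S,12R)-6-[(tert-butyldimethylsilyl)oxy]-12-methyl-3-sulfanyl-1-oxacyclododecane-2,5-dione | C[C@@H]1CCCCC[C@H](O[Si](C)(C)C(C)(C)C)C(=O)C[C@H](S)C(=O)O1 | intermediate
19 | (3S,3'S,6S,6'S,12R,12'R)-3,3'-sulfanediylbis{6-[(tert-butyldimethylsilyl)oxy]-12-methyl-1-oxacyclododecane-2,5-dione} | C[C@@H]1CCCCC[C@H](O[Si](C)(C)C(C)(C)C)C(=O)C[C@H](S[C@H]2CC(=O)[C@@H](O[Si](C)(C)C(C)(C)C)CCCCC[C@@H](C)OC2=O)C(=O)O1 | intermediate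
20 | thiocladospolide F, (3S,3'S,6S,6'S,12R,12'R)-3,3'-sulfanediylbis(6-hydroxy-12-methyl-1-oxacyclododecane-2,5-dione) | C[C@@H]1CCCCC[C@H](O)C(=O)C[C@H](S[C@H]2CC(=O)[C@@H](O)CCCCC[C@@H](C)OC2=O)C(=O)O1 | target

**Step count**
Total: 12 steps. Longest linear sequence: 8 steps (1–4 then 9–12, or 5–8 then 9–12).

**Three steps most likely to fail**

Step 12. The C3 configuration rests on substrate control only and has not been modelled here, so C3 epimers or mixed mono- and bis-adducts may form. The fallback is a stepwise, catalyst-controlled addition that sets out from 17. Thioacetic acid is added under a cinchona-derived bifunctional squaramide organocatalyst (toluene, −20 °C) to give (3S,6S,12R)-3-(acetylsulfanyl)-6-[(tert-butyldimethylsilyl)oxy]-12-methyl-1-oxacyclododecane-2,5-dione F1, which is freed from its C3 epimer by chromatography. Hydrazine acetate in DMF then releases thiol 18, now isolated, and 18 is added to a second equivalent of 17 under the same catalyst. The route is rejoined at 19, which is desilylated with aqueous HF as before.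

Step 11. The activated 4-oxo-enoate may isomerise to the Z acid through reversible DMAP addition, epimerise at C5, or oligomerise. The fallback closes the ring at the alcohol oxidation level and sets out from 15. Luche reduction (NaBH4, CeCl3·7H2O, MeOH, −40 °C) gives (2E,4RS,5S,11R)-5-[(tert-butyldimethylsilyl)oxy]-4,11-dihydroxydodec-2-enoic acid F2, whose C4 hydroxyl cannot lactonize across the E-alkene. Yamaguchi lactonization gives (3E,5RS,6S,12R)-6-[(tert-butyldimethylsilyl)oxy]-5-hydroxy-12-methyl-1-oxacyclododec-3-en-2-one F3, and Dess–Martin oxidation of the allylic alcohol comes back to 17.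

Step 9. The alkoxide Grignard reagent is poorly soluble and may reduce or eliminate the iodide instead of coupling. The fallback is a palladium-catalysed alkyl–alkyl Suzuki–Miyaura coupling that sets out from alkene 3 and tosylate 9. Hydroboration of 3 with 9-BBN in THF gives 9-[(4S)-4-[(tert-butyldimethylsilyl)oxy]-4-(furan-2-yl)butyl]-9-borabicyclo[3.3.1]nonane F4, and 9 with LiBr in acetone gives (R)-4-bromobutan-2-ol F5. Coupling of F4 and F5 with Pd(OAc)2, PCy3 and K3PO4·H2O in THF at rt comes back to 12 directly.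

**Further compounds**

F1 | step 12 | (3S,6S,12R)-3-(acetylsulfanyl)-6-[(tert-butyldimethylsilyl)oxy]-12-methyl-1-oxacyclododecane-2,5-dione | C[C@@H]1CCCCC[C@H](O[Si](C)(C)C(C)(C)C)C(=O)C[C@H](SC(C)=O)C(=O)O1
F2 | step 11 | (2E,4RS,5S,11R)-5-[(tert-butyldimethylsilyl)oxy]-4,11-dihydroxydodec-2-enoic acid | C[C@@H](O)CCCCC[C@H](O[Si](C)(C)C(C)(C)C)C(O)/C=C/C(=O)O
F3 | step 11 | (3E,5RS,6S,12R)-6-[(tert-butyldimethylsilyl)oxy]-5-hydroxy-12-methyl-1-oxacyclododec-3-en-2-one | C[C@@H]1CCCCC[C@H](O[Si](C)(C)C(C)(C)C)C(O)/C=C/C(=O)O1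
F4 | step 9 | 9-[(4S)-4-[(tert-butyldimethylsilyl)oxy]-4-(furan-2-yl)butyl]-9-borabicyclo[3.3.1]nonane | C(CC[C@H](O[Si](C)(C)C(C)(C)C)c1ccco1)B1C2CCCC1CCC2
F5 | step 9 | (R)-4-bromobutan-2-ol | C[C@@H](O)CCBr
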